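**Plan**

1. Numbering as 3,7-dioxabicyclo[3.3.0]octane: C1 (OH), C2 (aryl), O3, C4, C5 (H), C6 (aryl), O7, C8. Read from the SMILES the target is (1S,2R,5R,6R): OH, H-5, H-6 and the C2 aryl lie on the convex face, the C6 aryl is endo.
2. Retrosynthesis: H2 is taken off C5–C6 (bicyclic enol ether). Then C4–C5 and O7–C6 are cut together, which opens both rings to an acyclic aryl alkyne C5≡C6 carrying O3–CH2–OMe (a MOM ether) on C2 and O7 as a tert-butyl ether on C8. Then C1–C5 (acetylide + ketone), C1–C8 (acylation) and the C2 carbinol (keto ester reduction) are cut.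
3. Forward: chain assembly C2 → C1–C8 → C1–C5; rings A and B then close in one operation (C5 attacks the O3=C4H2+ ion, O7 closes on C6); last, syn hydrogenation of C5=C6.
4. Feature that makes the key step possible: C1 carries both tethers (C2–O3 towards C5, C8–O7 towards C6), and the C6 aryl ring has a para methoxy group that stabilises a vinyl cation at C6. The triple bond C5≡C6 can therefore take up C4 and O7 anti in one step.
5. Stereochemistry: C2 from catalytic asymmetric transfer hydrogenation; C1 from Cram-chelate alkynylation (the MOM group is chelator first, C4 source later). C5 and C6 come from syn addition of H2 to the enol ether: the forced cis ring fusion puts H-5 and H-6 on the OH face, which gives the endo C6 aryl that cationic closures at C6 do not give.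

Key step: step 7

Remark: compounds 1 and 6 are taken as commercial; the tert-butoxymethyl carbanion is made in the flask from methyl tert-butyl ether.

**Route**

Step 1
Reactants: 1 ethyl (3,4-dimethoxyphenyl)(oxo)acetate
Product: 2 ethyl (R)-(3,4-dimethoxyphenyl)(hydroxy)acetate
Conditions: RuCl[(S,S)-TsDPEN](p-cymene) (cat.), HCO2H/Et3N 5:2, DMF, 25 °C
Reagents that add atoms: none
Why: Noyori–Ikariya asymmetric transfer hydrogenation of an aryl α-keto ester, in which the catalyst tells aryl from ester and should deliver hydride to the face that gives the (R)-carbinol (the antipodal catalyst is taken if the sense proves opposite); this sets C2.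

Step 2
Reactants: 2 ethyl (R)-(3,4-dimethoxyphenyl)(hydroxy)acetate
Product: 3 ethyl (R)-(3,4-dimethoxyphenyl)(methoxymethoxy)acetate
Conditions: MOMCl, i-Pr2NEt, CH2Cl2, 0 → 25 °C
Reagents that add atoms: chloromethyl methyl ether, COCCl
Why: O-alkylation of the secondary alcohol with an α-chloro ether leaves the stereocentre untouched and installs the acetal that serves as chelating group in step 5 and as the source of C4 in step 7.

Step 3
Reactants: 3 ethyl (R)-(3,4-dimethoxyphenyl)(methoxymethoxy)acetate
Product: 4 (R)-2-(3,4-dimethoxyphenyl)-N-methoxy-2-(methoxymethoxy)-N-methylacetamide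
Conditions: MeNH(OMe)·HCl, AlMe3, CH2Cl2, 0 → 25 °C
Reagents that add atoms: N,O-dimethylhydroxylamine hydrochloride, CNOC.Cl
Why: Weinreb aminolysis of the ester by the aluminium amide is non-basic, so the acidic benzylic C2–H should not be removed and the configuration should be kept.

Step 4
Reactants: 4 (R)-2-(3,4-dimethoxyphenyl)-N-methoxy-2-(methoxymethoxy)-N-methylacetamide
Product: 5 (R)-1-tert-butoxy-3-(3,4-dimethoxyphenyl)-3-(methoxymethoxy)propan-2-one
Conditions: t-BuOMe, s-BuLi, KOt-Bu, THF, −78 °C; LiBr; then 4, −78 °C; aq NH4Cl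
Reagents that add atoms: tert-butoxymethyllithium, [Li]COC(C)(C)C
Why: Weinreb ketone synthesis with a hydroxymethyl-anion equivalent, in which the chelated tetrahedral intermediate stops at the ketone; it brings in C8 with O7 as a tert-butyl ether (a poor chelator in step 5, a cation trap in step 7).

Step 5
Reactants: 5 (R)-1-tert-butoxy-3-(3,4-dimethoxyphenyl)-3-(methoxymethoxy)propan-2-one; 6 4-ethynyl-1,2-dimethoxybenzene
Product: 8 (1R,2S)-2-(tert-butoxymethyl)-1,4-bis(3,4-dimethoxyphenyl)-1-(methoxymethoxy)but-3-yn-2-ol, via alkynylmagnesium bromide 7 (not isolated)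
Conditions: 6, EtMgBr, THF, 0 → 25 °C; then 5, −78 → −40 °C; aq NH4Cl
Reagents that add atoms: none
Why: Cram-chelate addition of an alkynyl Grignard reagent to an α-alkoxy ketone: magnesium bridges the ketone oxygen and the inner MOM oxygen on C2, the acetylide enters from the side of the small C2–H (anti to the aryl ring), and this sets C1 as S relative to C2 R, which is the arrangement with the C2 aryl cis to the C1 oxygen in ring A.

Step 6
Reactants: 8 (1R,2S)-2-(tert-butoxymethyl)-1,4-bis(3,4-dimethoxyphenyl)-1-(methoxymethoxy)but-3-yn-2-ol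
Product: 9 tert-butyl{[(1R,2S)-2-(tert-butoxymethyl)-1,4-bis(3,4-dimethoxyphenyl)-1-(methoxymethoxy)but-3-yn-2-yl]oxy}dimethylsilane
Conditions: TBSOTf, 2,6-lutidine, CH2Cl2, 0 → 25 °C
Reagents that add atoms: tert-butyldimethylsilyl trifluoromethanesulfonate, CC(C)(C)[Si](C)(C)OS(=O)(=O)C(F)(F)F
Why: Silylation of the hindered tertiary propargylic alcohol with a silyl triflate turns O1 into a poor nucleophile and a poor leaving group for step 7.

Step 7
Reactants: 9 tert-butyl{[(1R,2S)-2-(tert-butoxymethyl)-1,4-bis(3,4-dimethoxyphenyl)-1-(methoxymethoxy)but-3-yn-2-yl]oxy}dimethylsilane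
Product: 11 (1S,2R)-2,6-bis(3,4-dimethoxyphenyl)-3,7-dioxabicyclo[3.3.0]oct-5-en-1-ol, via silylated bicyclic enol ether 10 (not isolated)
Conditions: TMSOTf, 2,6-di-tert-butyl-4-methylpyridine, CH2Cl2, −78 → −30 °C; Et3N; then TBAF, THF, 0 → 25 °C
Reagents that add atoms: none
Why: Proposed new method: TMSOTf removes the methoxy group of the MOM ether as MeOSiMe3 and leaves the oxocarbenium ion O3=C4H2+, whose carbon is attacked by the near alkyne carbon C5 while the tert-butyl ether oxygen O7 adds to C6 from the other side of the triple bond and then loses its tert-butyl group as isobutene, so that C4 and O7 end up anti across the new C5=C6 enol ether double bond. The closest known reaction type is the alkynyl Prins cyclisation of oxocarbenium ions onto aryl alkynes, in which the exocyclic α-aryl vinyl cation is taken up by triflate, halide or water; its capture by a tethered ether oxygen that sheds a tert-butyl cation, as tert-butyl ethers and carbonates do in other cationic cyclisations, is the untested part. Ring A (O3–C4–C5–C1–C2) closes 5-exo-dig and ring B (O7–C6–C5–C1–C8) closes 5-endo onto the linear vinyl cation, which is geometrically open because O7 approaches C6 in the plane of the empty p orbital, the plane that already holds C1 and C4. No stereocentre is formed or touched: C1 and C2 pass through unchanged, and C5 and C6 are left as the enol ether for step 8. The step needs C4 to bond to C5 and not to C6, which the 4-methoxy group of the C6 aryl ring secures by stabilising positive charge at C6 only, and it needs the CH2 unit to stay on O3, which is secured because the hindered tert-butyl ether (O7) and silyl ether (O1) oxygens should add to the oxocarbenium ion only reversibly at low temperature. The silyl group on O1 and the hindered pyridine base should keep the product, a vinylogous acetal at C1, from ionising and aromatising to a furan before fluoride frees the hydroxyl under basic conditions.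

Step 8
Reactants: 11 (1S,2R)-2,6-bis(3,4-dimethoxyphenyl)-3,7-dioxabicyclo[3.3.0]oct-5-en-1-ol
Product: 12 (+)-gmelinol, (1S,2R,5R,6R)-2,6-bis(3,4-dimethoxyphenyl)-3,7-dioxabicyclo[3.3.0]octan-1-ol
Conditions: H2 (1–3 bar), 10% Pd/C, Et3N (cat.), EtOAc, 25 °C
Reagents that add atoms: none
Why: Heterogeneous hydrogenation of a glycal-type enol ether is a syn addition, and since only the cis-fused bicycle can form, hydrogen should add to C5 and C6 from the face of the C1 hydroxyl, which puts H-5 and H-6 cis and the C6 aryl endo (C5 R, C6 R); the amine keeps the catalyst surface from promoting loss of the C1 hydroxyl or hydrogenolysis.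

**Compound list**

1 | ethyl (3,4-dimethoxyphenyl)(oxo)acetate | CCOC(=O)C(=O)c1ccc(OC)c(OC)c1 | starting material
2 | ethyl (R)-(3,4-dimethoxyphenyl)(hydroxy)acetate | CCOC(=O)[C@H](O)c1ccc(OC)c(OC)c1 | intermediate
3 | ethyl (R)-(3,4-dimethoxyphenyl)(methoxymethoxy)acetate | CCOC(=O)[C@H](OCOC)c1ccc(OC)c(OC)c1 | intermediate
4 | (R)-2-(3,4-dimethoxyphenyl)-N-methoxy-2-(methoxymethoxy)-N-methylacetamide | CON(C)C(=O)[C@H](OCOC)c1ccc(OC)c(OC)c1 | intermediate
5 | (R)-1-tert-butoxy-3-(3,4-dimethoxyphenyl)-3-(methoxymethoxy)propan-2-one | CC(C)(C)OCC(=O)[C@H](OCOC)c1ccc(OC)c(OC)c1 | intermediate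
6 | 4-ethynyl-1,2-dimethoxybenzene | C#Cc1ccc(OC)c(OC)c1 | starting material
7 | [(3,4-dimethoxyphenyl)ethynyl]magnesium bromide | COc1ccc(C#C[Mg]Br)cc1OC | intermediate
8 | (1R,2S)-2-(tert-butoxymethyl)-1,4-bis(3,4-dimethoxyphenyl)-1-(methoxymethoxy)but-3-yn-2-ol | COCO[C@H](c1ccc(OC)c(OC)c1)[C@@](O)(COC(C)(C)C)C#Cc1ccc(OC)c(OC)c1 | intermediate
9 | tert-butyl{[(1R,2S)-2-(tert-butoxymethyl)-1,4-bis(3,4-dimethoxyphenyl)-1-(methoxymethoxy)but-3-yn-2-yl]oxy}dimethylsilane | COCO[C@H](c1ccc(OC)c(OC)c1)[C@@](O[Si](C)(C)C(C)(C)C)(COC(C)(C)C)C#Cc1ccc(OC)c(OC)c1 | intermediate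
10 | tert-butyl{[(1S,2R)-2,6-bis(3,4-dimethoxyphenyl)-3,7-dioxabicyclo[3.3.0]oct-5-en-1-yl]oxy}dimethylsilane | COc1ccc([C@H]2OCC3=C(c4ccc(OC)c(OC)c4)OC[C@]23O[Si](C)(C)C(C)(C)C)cc1OC | intermediate
11 | (1S,2R)-2,6-bis(3,4-dimethoxyphenyl)-3,7-dioxabicyclo[3.3.0]oct-5-en-1-ol | COc1ccc([C@H]2OCC3=C(c4ccc(OC)c(OC)c4)OC[C@]23O)cc1OC | intermediate
12 | (+)-gmelinol, (1S,2R,5R,6R)-2,6-bis(3,4-dimethoxyphenyl)-3,7-dioxabicyclo[3.3.0]octan-1-ol | COc1ccc([C@H]2OC[C@@H]3[C@H](c4ccc(OC)c(OC)c4)OC[C@]23O)cc1OC | target

Total step count: 8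
Longest linear sequence: 8 steps (1 → 12)

**Steps most likely to fail**

1. Step 7 (Proposed new method).
 - What may go wrong: the O3=CH2+ ion may be taken up irreversibly by an oxygen (a cyclic formal with O1 after loss of the silyl group, or transfer of the CH2 unit to O7) or by the C2 aryl ring before the alkyne reacts. The vinyl cation may be taken up by triflate. The enol ether product may ionise at C1–O and aromatise.
 - Fallback (known reaction types only): it sets out from ketone 5 and comes back to the route at 12. The magnesium enolate of 3′,4′-dimethoxyacetophenone (LDA, then MgBr2·OEt2, THF, −78 °C) is added to 5 under the same chelate control and should give the aldol (3S,4R)-3-(tert-butoxymethyl)-1,4-bis(3,4-dimethoxyphenyl)-3-hydroxy-4-(methoxymethoxy)butan-1-one F1. TMSOTf/Et3N (CH2Cl2, −78 → 0 °C) should convert it into the bis-silyl compound (enol silane of the aryl ketone, O1 trimethylsilyl ether) F2. Catalytic TMSOTf with the hindered pyridine at −78 °C then ionises the MOM group, and the enol silane, a far better nucleophile than the alkyne, should close ring A by an intramolecular Mukaiyama-type addition to give the 4-aroyl-tetrahydrofuran F3 (both C5 epimers). CF3CO2H and Et3SiH in CH2Cl2 at 0 °C then cleave the tert-butyl and silyl ethers; the keto diol should close to the cis-fused bicyclic lactol F4 (the C5 epimer that cannot close equilibrates through the enol). The oxocarbenium ion at C6 is reduced by the silane from the convex face, which should give the endo C6 aryl of 12.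

2. Step 8.
 - What may go wrong: slow hydrogen uptake at the tetrasubstituted double bond; hydrogenolysis of the allylic C1–O and C4–O3 or the benzylic C–O bonds on palladium; loss of the free C1 hydroxyl (aromatisation) on a slightly acidic catalyst surface.
 - Fallback: it sets out from 10, which is then isolated after the amine quench of step 7 instead of being desilylated, and comes back at 12. Ionic hydrogenation (Et3SiH, CF3CO2H, CH2Cl2, −78 → −40 °C) should protonate C5 to the only accessible cis-fused oxocarbenium ion and deliver hydride to C6 from the convex face, while the silyl ether keeps the C1–O bond from ionising. This should give the silyl ether of the target, tert-butyl{[(1S,2R,5R,6R)-2,6-bis(3,4-dimethoxyphenyl)-3,7-dioxabicyclo[3.3.0]octan-1-yl]oxy}dimethylsilane F5; TBAF in THF then gives 12.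

3. Step 5.
 - What may go wrong: proton transfer from the acidic benzylic C2–H of ketone 5 to the aryl acetylide (enolisation, with loss of conversion and erosion of the C2 configuration), and incomplete chelate control at C1.
 - Fallback: it sets out from 5 and comes back at 8, and forms the aryl–alkyne bond last. The smaller, less basic cerium(III) (trimethylsilyl)acetylide (Me3SiC≡CH, n-BuLi, CeCl3, THF, −78 °C; the oxophilic metal still chelates the MOM oxygen) should give (1R,2S)-2-(tert-butoxymethyl)-1-(3,4-dimethoxyphenyl)-1-(methoxymethoxy)-4-(trimethylsilyl)but-3-yn-2-ol F6. K2CO3 in MeOH removes the C-silyl group to give the terminal alkyne (1R,2S)-2-(tert-butoxymethyl)-1-(3,4-dimethoxyphenyl)-1-(methoxymethoxy)but-3-yn-2-ol F7. Sonogashira coupling with 4-iodo-1,2-dimethoxybenzene (PdCl2(PPh3)2, CuI, Et3N, 25 °C) returns to 8.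

**Further compounds**

F1 | step 7 | (3S,4R)-3-(tert-butoxymethyl)-1,4-bis(3,4-dimethoxyphenyl)-3-hydroxy-4-(methoxymethoxy)butan-1-one | COCO[C@H](c1ccc(OC)c(OC)c1)[C@@](O)(COC(C)(C)C)CC(=O)c1ccc(OC)c(OC)c1
F2 | step 7 | bis-silyl compound: enol silane of F1 with O1 trimethylsilyl ether (enol geometry not specified) | COCO[C@H](c1ccc(OC)c(OC)c1)[C@@](O[Si](C)(C)C)(COC(C)(C)C)C=C(O[Si](C)(C)C)c1ccc(OC)c(OC)c1
F3 | step 7 | [(4S,5R)-4-(tert-butoxymethyl)-5-(3,4-dimethoxyphenyl)-4-(trimethylsilyloxy)oxolan-3-yl](3,4-dimethoxyphenyl)methanone (epimers at the aroyl-bearing carbon) | COc1ccc([C@H]2OCC(C(=O)c3ccc(OC)c(OC)c3)[C@]2(O[Si](C)(C)C)COC(C)(C)C)cc1OC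
F4 | step 7 | cis-fused bicyclic lactol, 2,6-bis(3,4-dimethoxyphenyl)-3,7-dioxabicyclo[3.3.0]octane-1,6-diol (anomers at C6) | COc1ccc([C@H]2OC[C@@H]3C(O)(c4ccc(OC)c(OC)c4)OC[C@]23O)cc1OC
F5 | step 8 | tert-butyl{[(1S,2R,5R,6R)-2,6-bis(3,4-dimethoxyphenyl)-3,7-dioxabicyclo[3.3.0]octan-1-yl]oxy}dimethylsilane | COc1ccc([C@H]2OC[C@@H]3[C@H](c4ccc(OC)c(OC)c4)OC[C@]23O[Si](C)(C)C(C)(C)C)cc1OC
F6 | step 5 | (1R,2S)-2-(tert-butoxymethyl)-1-(3,4-dimethoxyphenyl)-1-(methoxymethoxy)-4-(trimethylsilyl)but-3-yn-2-ol | COCO[C@H](c1ccc(OC)c(OC)c1)[C@@](O)(COC(C)(C)C)C#C[Si](C)(C)C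
F7 | step 5 | (1R,2S)-2-(tert-butoxymethyl)-1-(3,4-dimethoxyphenyl)-1-(methoxymethoxy)but-3-yn-2-ol | COCO[C@H](c1ccc(OC)c(OC)c1)[C@@](O)(COC(C)(C)C)C#C
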